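The earlier runs and the new flask were computed with constants of no real substance.

The meeting had 4 questions on the flask, which is the maple run carried on, and 5 options to weigh.

| setting | maple | birch | flask |
|---|---|---|---|
| starting material | 0.014 M | 0.014 M | 0.014 M |
| reagent | 0.0154 M | 0.0154 M | 0.0154 M |
| free catalyst | 0.35 mM | 0.35 mM | 0.35 mM |
| temperature | 25 °C | 20 °C | 25 °C |
| remark | the very flask that is asked about, followed so far | run made earlier |  |
| time |  |  | 2.0 h |

| run | time / min | product / % | starting material / % |
|---|---|---|---|
| maple | 15.0 | 5.7 | 60.1 |
| maple | 30.0 | 8.3 | 42.7 |
| maple | 40.0 | 8.9 | 36.0 |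
| maple | 60.0 | 9.8 | 28.4 |
| maple | 80.0 | 11.0 | 26.4 |
| maple | 90.0 | 10.0 | 27.1 |
| birch | 15.0 | 2.8 | 75.8 |
| birch | 30.0 | 6.7 | 57.2 |
| birch | 40.0 | 8.9 | 49.0 |
| birch | 60.0 | 11.1 | 39.5 |
| birch | 80.0 | 13.5 | 30.0 |
| birch | 90.0 | 13.4 | 26.5 |

(standard deviation of a reading: 1 percentage point)

- grey: change nothing and wait 4.0 h more
- blue: at 2.0 h take out 90 % of the product then present, then wait 4.0 h
- amber: at 2.0 h add reagent, 100 % of the amount charged, then wait 4.0 h
- green: at 2.0 h raise the temperature by 15 K, then wait 4.0 h
- ochre: at 2.0 h add free catalyst, 100 % of the amount charged, then wait 4.0 h

- product that was removed still counts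
- additions bring no volume worth counting

- product, in percent of the starting material first charged, at 2.0 h
- which option adds most product ("none" when 2 percentage points or less is all one gets) (grey / blue / amber / green / ochre / none)
- product present, with what was taken out counted in, in percent of the starting material first charged, after blue
- product present, with what was taken out counted in, in percent of the starting material first charged, after amber

The chair reported that in the maple run, from 60.0 min to 90.0 min, product read 9.8 %, 11.0 % and 10.0 %, while starting material still read 27.1 %. I took the mean of these product readings, 10.3 %. I then proposed counting this late product against the catalyst charged, with the charges of the maple run held as they were. That gives 4.11 for N, the product made per free catalyst charged, c(product) over c(free catalyst) as charged, the usual turnover number.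

I added that if each product takes one reagent, this product has used 9.33 % of the reagent charge, so in the maple run neither charged partner has run out. A colleague pointed to the birch run at 20 °C, which read 13.4 % of product, more than the maple mean, with starting material still falling to 26.5 %. The stop in the maple run is therefore no ceiling set by product itself.

My reckoning for the flask was about 10.3 % now. Ochre was my choice: a second charge of free catalyst would meet the 27.1 % of starting material read last, less than the full charge, so I expected a gain, but below the 10.3 % of the first charge.

The forecaster gave 10.4 % (9.6 % to 11.3 %) and chose ochre. For blue the forecast was 10.5 % (9.6 % to 12.5 %) and for amber 10.6 % (9.6 % to 12.5 %), on the ground that “Heat, more reagent, removing product and waiting do nothing”. The forecaster expected about 3 points from ochre.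

The flask gave 12.9 % at 2.0 h, and the best option was ochre, adding 8.7 percentage points. Grey added 1.3 points, blue 1.3 points, amber 1.7 points and green 0.96 points. Blue ended at 14.2 % and amber at 14.5 %.

    reagent + catalyst intermediate A → catalyst intermediate B (k = 1.61 /M/s, Ea = 45.0 kJ/mol)
    starting material + free catalyst ⇌ catalyst intermediate A (K = 34.0 /M, k = 0.423 /M/s, Ea = 49.0 kJ/mol, ΔH = −25.0 kJ/mol)
    free catalyst → spent catalyst (k = 2.83 × 10⁻⁴ /s, Ea = 84.0 kJ/mol)
    starting material ⇌ dormant form (K = 2.40, k = 5.42 × 10⁻⁴ /s, Ea = 98.0 kJ/mol, ΔH = −54.0 kJ/mol)
    catalyst intermediate B → free catalyst + product (k = 0.0270 /s, Ea = 73.0 kJ/mol)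
    (constants at 25 °C)

In the flask, starting material passed into the dormant form early, half of that step's turnover being done by 0.216 h, and the dormant form stood at 60.2 % at 1.00 h, while free catalyst fell to 14.9 % of its charge by 2.00 h, with spent catalyst at 83.9 % and product at 5.15 turnovers. The neighbouring flask charged with 0.0014 M of free catalyst also came down to 14.6 % of its charge, and there N of 4.11 comes to 41.1 % of the starting material, while that flask gave 39.0 %.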